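If a run decays towards a floor rather than towards zero, the floor is a small correction while the flask is full and a large one late, so you can reckon the decay first and then the correction. Here are the flasks and the question.

the same everywhere: gas phase 11 mM (held)
- beta: starting material 0.26 M (in portions, 3); catalyst 0.083 mM; temperature 35 °C; run made earlier; portions every 5.0 min
- delta: starting material 0.26 M (in portions, 3); catalyst 0.26 mM; temperature 50 °C; run made earlier; portions every 5.0 min
- zeta: starting material 0.26 M (in portions, 3); catalyst 0.83 mM; temperature 35 °C; run made earlier; portions every 5.0 min
- alpha: starting material 0.17 M (in portions, 3); catalyst 0.36 mM; temperature 50 °C; run made earlier; portions every 5.0 min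
- birch: starting material 0.26 M (in portions, 3); catalyst 0.36 mM; temperature 40 °C; the portions of starting material follow each other after 10 min, the first at the start; time 30 min
- larch: starting material 0.40 M (in portions, 3); catalyst 0.10 mM; temperature 40 °C; the portions of starting material follow each other after 5.0 min, the first at the start; time 30 min
- alder: starting material 0.26 M (in portions, 3); catalyst 0.20 mM; temperature 60 °C; the portions of starting material follow each other after 5.0 min, the first at the start; time 30 min
- maple: starting material 0.060 M (in portions, 3); catalyst 0.20 mM; temperature 40 °C; the portions of starting material follow each other after 5.0 min, the first at the start; time 30 min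
- ash: starting material 0.40 M (in portions, 3); catalyst 0.80 mM; temperature 40 °C; the portions of starting material follow each other after 20 min, the first at the start; time 30 min
- cedar: starting material 0.26 M (in portions, 3); catalyst 0.36 mM; temperature 40 °C; the portions of starting material follow each other after 5.0 min, the first at the start; time 30 min

| run | time / min | product / % | starting material / % |
|---|---|---|---|
| beta | 2.50 | 2 | 32 |
| beta | 6.00 | 4 | 63 |
| beta | 12.0 | 8 | 94 |
| beta | 30.0 | 23 | 71 |
| delta | 2.50 | 4 | 30 |
| delta | 6.00 | 12 | 54 |
| delta | 12.0 | 33 | 66 |
| delta | 20.0 | 60 | 40 |
| zeta | 4.00 | 8 | 21 |
| zeta | 10.0 | 31 | 37 |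
| zeta | 20.0 | 74 | 27 |
| zeta | 30.0 | 86 | 12 |
| alpha | 1.50 | 4 | 26 |
| alpha | 4.00 | 9 | 24 |
| alpha | 8.00 | 22 | 44 |
| alpha | 20.0 | 69 | 33 |

(standard deviation of a reading: 1.5 percentage points)

- the earlier runs were read with a standard deviation of 1.5 percentage points
- at the start none of the gas phase is in solution
- percentages count the whole charge, also what has not yet gone in
- a reading or a percentage of product counts all its forms, free or not

- the flasks by amount of product, in percent of the starting material charged, highest first, at 30 min (birch / larch / alder / maple / ash / cedar)
- the amount of product, in percent of the starting material charged of the flask you put first, at 30 min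
- the amount of product, in percent of the starting material charged of the flask you put last, at 30 min

Take the rate as proportional to catalyst and to free starting material, a pseudo-first-order decay with constant k. In beta, the last portion is in by 12.0 min, and starting material falls from 94% to 71% at 30.0 min, so k reads 0.0156 min⁻¹. Zeta has ten times that catalyst, so between 20.0 min and 30.0 min its reading should shrink to a fraction 0.210. It goes from 27% to 12%, a fraction 0.444, which is more than expected. Read that shortfall as a level the decay approaches: 8.00% of zeta's charge.

The weak link is beta's k, which was read as if that level were zero. Subtracting it from both beta readings gives k = 0.0173 min⁻¹, and zeta's expected fraction becomes 0.177. Repeating the step gives a reading of 22.8 mM, with the scatter of the four readings behind it. This is the floor F, the concentration of starting material I take a run to approach at its end. I take F as a concentration, the same for any charge, which these readings do not test, and I leave the gap between 35 °C and 40 °C uncorrected.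

For a charge c, the product share is then (1 − F/c)(1 − exp(−kt)), with k scaled to the flask's catalyst and t counted from the middle portion, here 25.0 min. In larch, k is 0.0208 min⁻¹ and F is 5.70% of the charge, which gives 38.3%. Maple has twice larch's catalyst, so k is 0.0417 min⁻¹, but F is 38.0% of its charge, which gives 40.1%. By this reckoning maple ends narrowly above larch, and I commit to larch last at 38.3%, leaving the head of the list unreckoned.

The forecast differs: it reads high loading as “so it looks saturated” and gives alder > maple > cedar > birch > ash > larch, with 88% first and 22% last.

The flasks give alder > cedar > birch > ash > maple > larch: alder 82.5%, maple 42.8% and larch 35.0%, crystals counted in.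

    gas phase ⇌ dissolved gas, rate k1*(csat - [dissolved gas]) (kL = 50.1 min⁻¹)
    starting material + dissolved gas + catalyst ⇌ catalyst + product (K = 30.0 L mol⁻¹, k = 17100 L² mol⁻² min⁻¹, Ea = 36.0 kJ mol⁻¹, ΔH = 18.0 kJ mol⁻¹)
    crystals ⇌ product, rate k3*(cs3 - [product]) while solid is left; crystals form when [product] > cs3 (solubility = 5.50 mM, k = 4.69 min⁻¹)
    (constants at 40 °C)

At 300 min, maple still holds 27.8% of its charge as starting material, which is 16.7 mM. Take a further flask like larch but charged with 0.10 M of starting material. There F is 22.8% of the charge, and at larch's k the formula gives 31.3%; that flask gives 30.7%.

(All runs are calculated for substances that don't exist; the scatter is artificial.)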